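The partner was the reagent I followed in this flask: each portion dosed either decays or couples with the intermediate.

substrate 20 mM; partner 20.0 mM (fed, over 20 s); free catalyst 1.0 mM; second catalyst 1.4 mM; time 15 min

    partner → decomposed reagent (k1 = 0.23 /s)
    substrate + free catalyst → free catalyst + intermediate (k2 = 45 /M/s)
    partner + second catalyst + intermediate → second catalyst + product (k3 = 1100 /M²/s)

* the product standing at 15 min, as a percentage of the substrate charged
* the intermediate standing at 15 min, as a percentage of the substrate charged

I asked first what the end state must be. The partner lives 4.35 s and the substrate 22.2 s, both far shorter than the 15 min allowed. So I took the end to be intermediate and product summing to the substrate charged, with the product set by the partner charge times one number.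

That number is the coupling share, the fraction of dosed partner that couples instead of decaying. It is the pseudo-first-order coupling constant, 1100 /M²/s times c(second catalyst) times c(intermediate), divided by itself plus 0.23 /s.

The partner's life is shorter than the 20 s feed, so an average portion is consumed about 14.3 s after dosing starts. Counting no intermediate lost to product, c(intermediate) then stands near 9.51 mM. The coupling constant is 0.0147 /s, less than the decay constant, and the share is 5.99%.

The weak link was that single moment: c(intermediate) rises along a curve, not a straight line. Averaged over the feed and over each portion's exponential life, it came to 8.97 mM. This gave a coupling share of 5.67%. I committed to 5.67% product and 94.3% intermediate.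

The forecast gave 5.3% product (range 4.8% to 5.8%) and 94.7% intermediate (range 94.2% to 95.2%), opening from this: “The partner is the limiting factor because it decomposes quickly”. My product figure was higher than the forecast's by 0.37 percentage points.

The flask stood at 5.32% product and 94.7% intermediate, inside both of the forecast's ranges and 0.34 points below my product figure. For the neighbour flask with 4.0 mM of free catalyst, I reckoned the coupling share anew. The average c(intermediate) becomes 17.0 mM, and the coupling share becomes 10.2%, so I expected 10.2% product. That neighbour flask gave 9.63% product and 90.4% intermediate.

The constants belong to no real substance; the rest is arithmetic.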